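The isoflavan is cut at C3–C4. C4 is the benzylic carbon of ring A and the phenolic O2' of ring B sits two atoms from C3, so a temporary O2'–C4 benzyl ether turns this bond into the product of an intramolecular 1,5 C–H insertion. Decomposition of an aryldiazoacetate (ring B, C3, ester as latent C2) bearing the ring A benzyl group on O2' by a chiral dirhodium carboxylate forges C3–C4, sets C3 and closes a cis-dihydrobenzofuran in one operation. Ester reduction, Mitsunobu closure of ring C to a pterocarpan and hydrogenolysis of C4–O2' then unveil the 2'-hydroxyisoflavan, which is prenylated and annulated late.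

Key step: step 8

Assumption (sense of induction): Rh2(S-PTTL)4 is taken to deliver the (2R,3S) antipode of 11; should it favour the mirror image, Rh2(R-PTTL)4, made from D-tert-leucine, is used in step 8 without any other change.
Numbering: isoflavan locants are used for all intermediates (ring C: O1, C2, C3, C4; ring A: C4a–C8a; ring B: C1'–C6').

Step 1
Reactants: 1 2,4-dihydroxybenzaldehyde
Product: 2 2-hydroxy-4-(triisopropylsilyloxy)benzaldehyde
Conditions: TIPSCl (1.05 equiv), imidazole, CH2Cl2, 0 °C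
Reagents that add atoms: chlorotriisopropylsilane, CC(C)[Si](Cl)(C(C)C)C(C)C
Why: Silyl ether formation at a phenol: the 2-OH is held in a hydrogen bond to the formyl oxygen, so the bulky silyl chloride should react only at the 4-OH (the future O7).

Step 2
Reactants: 2 2-hydroxy-4-(triisopropylsilyloxy)benzaldehyde
Product: 3 2-formyl-5-(triisopropylsilyloxy)phenyl pivalate
Conditions: PivCl, Et3N, DMAP (cat.), CH2Cl2, 0 °C to rt
Reagents that add atoms: pivaloyl chloride, CC(C)(C)C(=O)Cl
Why: DMAP-catalysed O-acylation of the remaining phenol (the future O1); the hindered pivalate is chosen because it resists acyl transfer and is later cleaved by LiAlH4 in the same operation that reduces the ester.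

Step 3
Reactants: 3 2-formyl-5-(triisopropylsilyloxy)phenyl pivalate
Product: 4 2-(hydroxymethyl)-5-(triisopropylsilyloxy)phenyl pivalate
Conditions: BH3·THF, THF, 0 °C; MeOH quench
Reagents that add atoms: none
Why: Chemoselective borane reduction of the aldehyde in the presence of the aryl ester; the alcohol is delivered as a neutral borate ester and never as a free alkoxide, which should prevent O-to-O migration of the neighbouring pivaloyl group.

Step 4
Reactants: 5 2,4-dihydroxyphenylacetic acid
Product: 6 6-hydroxybenzofuran-2(3H)-one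
Conditions: TsOH·H2O (cat.), PhMe, reflux (Dean–Stark)
Reagents that add atoms: none
Why: Acid-catalysed lactonisation with azeotropic removal of water; the five-membered aryl lactone ties up O2' and the carboxyl group at once, leaving O4' as the only free hydroxyl and so fixing the regiochemistry of the next step.

Step 5
Reactants: 6 6-hydroxybenzofuran-2(3H)-one
Product: 8 methyl 2-[2-hydroxy-4-(methoxymethoxy)phenyl]acetate, via 6-(methoxymethoxy)benzofuran-2(3H)-one 7 (not isolated)
Conditions: MOMCl (1.1 equiv), i-Pr2NEt, THF, 0 °C to rt; then MeOH, K2CO3 (1.5 equiv), 0 °C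
Reagents that add atoms: chloromethyl methyl ether, COCCl; methanol, CO
Why: MOM ether formation at the only free phenol, then base-catalysed transesterification of the activated aryl lactone by methanol (added before the carbonate so that surplus MOMCl is destroyed), which releases O2' and the methyl ester together.

Step 6
Reactants: 4 2-(hydroxymethyl)-5-(triisopropylsilyloxy)phenyl pivalate; 8 methyl 2-[2-hydroxy-4-(methoxymethoxy)phenyl]acetate
Product: 9 methyl 2-{4-(methoxymethoxy)-2-[2-(pivaloyloxy)-4-(triisopropylsilyloxy)benzyloxy]phenyl}acetate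
Conditions: PPh3, DIAD, THF, 0 °C to rt
Reagents that add atoms: none
Why: Mitsunobu etherification of a phenol with a primary benzylic alcohol builds the temporary O2'–C4 ether under neutral conditions, avoiding both a labile 4-silyloxybenzyl halide and any base that could cleave or shift the pivalate.

Step 7
Reactants: 9 methyl 2-{4-(methoxymethoxy)-2-[2-(pivaloyloxy)-4-(triisopropylsilyloxy)benzyloxy]phenyl}acetate
Product: 10 methyl 2-diazo-2-{4-(methoxymethoxy)-2-[2-(pivaloyloxy)-4-(triisopropylsilyloxy)benzyloxy]phenyl}acetate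
Conditions: p-ABSA, DBU, MeCN, 0 °C to rt
Reagents that add atoms: 4-acetamidobenzenesulfonyl azide, CC(=O)Nc1ccc(cc1)S(=O)(=O)N=[N+]=[N-]
Why: Regitz diazo transfer to the arylacetate enolate generated by DBU; aryl silyl ether, MOM ether and hindered aryl ester should tolerate the amidine base at or below room temperature.

Step 8
Reactants: 10 methyl 2-diazo-2-{4-(methoxymethoxy)-2-[2-(pivaloyloxy)-4-(triisopropylsilyloxy)benzyloxy]phenyl}acetate
Product: 11 methyl (2R,3S)-6-(methoxymethoxy)-2-[2-(pivaloyloxy)-4-(triisopropylsilyloxy)phenyl]-2,3-dihydrobenzofuran-3-carboxylate (cis)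
Conditions: Rh2(S-PTTL)4 (1 mol %), PhMe, −60 °C, slow addition of 10
Reagents that add atoms: none
Why: Loss of N2 at Rh2(S-PTTL)4, dirhodium tetrakis[N-phthaloyl-(S)-tert-leucinate], a carboxylate-bridged dimer of divalent rhodium, gives a donor–acceptor carbenoid at C3 that inserts through a concerted, hydride-transfer-like three-centre transition state into one of the two enantiotopic benzylic C4–H bonds, which are activated by the adjacent O2' and by the electron-rich ring A. The closest known reaction type is the enantioselective intramolecular 1,5 C–H insertion of ortho-benzyloxy aryldiazoacetates to cis-2-aryl-2,3-dihydrobenzofuran-3-carboxylates under chiral dirhodium carboxylate catalysis. The only ring closed is the temporary dihydrofuran, formed by 1,5 insertion, that is, by bonding the carbenoid carbon to the fifth atom of the chain C3–C1'–C2'–O2'–C4. C3 (S here, the future 3R centre) is set by the face of the carbenoid that the phthalimido walls of the catalyst leave open, and C4 (R) follows from the compact transition state that places aryl and ester cis. The step needs C–H insertion to outrun oxonium ylide formation at O2', Büchner addition to ring A and carbene dimerisation, which the doubly activated C–H bond, the five-membered geometry, low temperature, slow addition and a non-coordinating solvent should secure. The cis ester is configurationally labile at C3 and is carried on without exposure to base.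

Step 9
Reactants: 11 methyl (2R,3S)-6-(methoxymethoxy)-2-[2-(pivaloyloxy)-4-(triisopropylsilyloxy)phenyl]-2,3-dihydrobenzofuran-3-carboxylate
Product: 12 2-[(2R,3R)-3-(hydroxymethyl)-6-(methoxymethoxy)-2,3-dihydrobenzofuran-2-yl]-5-(triisopropylsilyloxy)phenol (cis)
Conditions: LiAlH4, THF, −20 to 0 °C; then H2O, aq. NaOH
Reagents that add atoms: none
Why: Hydride reduction of the methyl ester to the primary alcohol (C2) with concurrent reductive cleavage of the aryl pivalate; fast reduction at low temperature removes the acidifying carbonyl before C3 can epimerise, and the change of the C3 descriptor from S to R reflects only the new CIP priorities.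

Step 10
Reactants: 12 2-[(2R,3R)-3-(hydroxymethyl)-6-(methoxymethoxy)-2,3-dihydrobenzofuran-2-yl]-5-(triisopropylsilyloxy)phenol
Product: 13 (6aR,11aR)-9-(methoxymethoxy)-3-(triisopropylsilyloxy)-6a,11a-dihydro-6H-benzofuro[3,2-c]chromene (cis-pterocarpan)
Conditions: PPh3, DIAD, THF (0.02 M), 0 °C to rt
Reagents that add atoms: none
Why: Intramolecular Mitsunobu etherification: the ring A phenol displaces the activated primary alcohol at C2 in a six-membered closure of ring C, and because the tether holds the substituents at C3 and C4 cis, only the cis-fused pterocarpan can form and no stereocentre is touched.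

Step 11
Reactants: 13 (6aR,11aR)-9-(methoxymethoxy)-3-(triisopropylsilyloxy)-6a,11a-dihydro-6H-benzofuro[3,2-c]chromene
Product: 14 5-(methoxymethoxy)-2-[(3R)-7-(triisopropylsilyloxy)-3,4-dihydro-2H-chromen-3-yl]phenol
Conditions: H2 (1 atm), 10% Pd/C, EtOAc–AcOH (10:1), rt
Reagents that add atoms: none
Why: Hydrogenolysis of the doubly activated benzylic C4–O2' bond, the known reductive opening of pterocarpans to 2'-hydroxyisoflavans, removes the tether, turns C4 into a methylene group and leaves C3 (now 3R), the aryl silyl ether and the MOM ether untouched.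

Step 12
Reactants: 15 2-methylbut-3-en-2-ol
Product: 17 isobutyl 2-methylbut-3-en-2-yl carbonate, via lithium 2-methylbut-3-en-2-olate 16 (not isolated)
Conditions: n-BuLi, THF, −78 °C; then i-BuOCOCl, −78 to 0 °C
Reagents that add atoms: isobutyl chloroformate, CC(C)COC(=O)Cl
Why: Deprotonation of the tertiary alcohol and O-acylation of the lithium alkoxide with a chloroformate gives the mixed carbonate needed as a 1,1-dimethylallyl donor.

Step 13
Reactants: 14 5-(methoxymethoxy)-2-[(3R)-7-(triisopropylsilyloxy)-3,4-dihydro-2H-chromen-3-yl]phenol; 17 isobutyl 2-methylbut-3-en-2-yl carbonate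
Product: 18 triisopropyl({(3R)-3-[4-(methoxymethoxy)-2-(2-methylbut-3-en-2-yloxy)phenyl]-3,4-dihydro-2H-chromen-7-yl}oxy)silane
Conditions: Pd(PPh3)4 (5 mol %), THF, 0 °C
Reagents that add atoms: none
Why: Tsuji–Trost O-allylation: zerovalent palladium ionises the tertiary carbonate with loss of CO2, the isobutoxide released deprotonates the phenol, and under kinetic control at low temperature the phenoxide attacks the substituted terminus of the 1,1-dimethylallyl palladium complex to give the tertiary ether at O2', the only free hydroxyl.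

Step 14
Reactants: 18 triisopropyl({(3R)-3-[4-(methoxymethoxy)-2-(2-methylbut-3-en-2-yloxy)phenyl]-3,4-dihydro-2H-chromen-7-yl}oxy)silane
Product: 20 3-(methoxymethoxy)-2-(3-methylbut-2-en-1-yl)-6-[(3R)-7-(triisopropylsilyloxy)-3,4-dihydro-2H-chromen-3-yl]phenol, via 6-prenylcyclohexa-2,4-dienone 19 (not isolated)
Conditions: PhNEt2, 130 °C
Reagents that add atoms: none
Why: Aromatic Claisen rearrangement: the [3,3] shift can only reach C3', the single unsubstituted position ortho to O2', delivers the allyl unit with inversion as a prenyl group, and the dienone tautomerises to the phenol; the weakly basic solvent suppresses acid-induced loss of the tertiary allyl group.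

Step 15
Reactants: 20 3-(methoxymethoxy)-2-(3-methylbut-2-en-1-yl)-6-[(3R)-7-(triisopropylsilyloxy)-3,4-dihydro-2H-chromen-3-yl]phenol
Product: 21 2-(3-methylbut-2-en-1-yl)-4-[(3R)-7-(triisopropylsilyloxy)-3,4-dihydro-2H-chromen-3-yl]benzene-1,3-diol
Conditions: HCl (1 M in MeOH), 25–40 °C
Reagents that add atoms: none
Why: Acid-catalysed acetal exchange of the aryl MOM ether with methanol; dilute acid at mild temperature should cleave the acetal faster than it protonates the prenyl alkene, and aryl triisopropylsilyl ethers resist these conditions.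

Step 16
Reactants: 21 2-(3-methylbut-2-en-1-yl)-4-[(3R)-7-(triisopropylsilyloxy)-3,4-dihydro-2H-chromen-3-yl]benzene-1,3-diol; 22 3-methylbut-2-enal (prenal)
Product: 24 2,2-dimethyl-8-(3-methylbut-2-en-1-yl)-6-[(3R)-7-(triisopropylsilyloxy)-3,4-dihydro-2H-chromen-3-yl]-2H-chromen-7-ol, via ortho-quinone methide 23 (not isolated)
Conditions: ethylenediammonium diacetate (20 mol %), PhMe, reflux
Reagents that add atoms: none
Why: Amine-catalysed condensation of the resorcinol with the enal at C5', the only free position ortho to a hydroxyl, then dehydration and oxa-6π electrocyclisation of the ortho-quinone methide (formal [3+3] chromene annulation); with C3' blocked by the prenyl group and O7 silylated, the pyran can close only between O4' and C5'.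

Step 17
Reactants: 24 2,2-dimethyl-8-(3-methylbut-2-en-1-yl)-6-[(3R)-7-(triisopropylsilyloxy)-3,4-dihydro-2H-chromen-3-yl]-2H-chromen-7-ol
Product: 25 (3R)-3-[7-hydroxy-2,2-dimethyl-8-(3-methylbut-2-en-1-yl)-2H-chromen-6-yl]-3,4-dihydro-2H-chromen-7-ol (CNP0331403.1)
Conditions: Bu4NF, AcOH, THF, 0 °C
Reagents that add atoms: none
Why: Fluoride-induced cleavage of the aryl silyl ether, buffered with acetic acid to keep the polyphenol from standing as a phenoxide, affects neither the chromene, the prenyl group nor C3.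

Compound list
1 | 2,4-dihydroxybenzaldehyde | O=Cc1ccc(O)cc1O | starting material
2 | 2-hydroxy-4-(triisopropylsilyloxy)benzaldehyde | O=Cc1ccc(O[Si](C(C)C)(C(C)C)C(C)C)cc1O | intermediate
3 | 2-formyl-5-(triisopropylsilyloxy)phenyl pivalate | O=Cc1ccc(O[Si](C(C)C)(C(C)C)C(C)C)cc1OC(=O)C(C)(C)C | intermediate
4 | 2-(hydroxymethyl)-5-(triisopropylsilyloxy)phenyl pivalate | OCc1ccc(O[Si](C(C)C)(C(C)C)C(C)C)cc1OC(=O)C(C)(C)C | intermediate
5 | 2,4-dihydroxyphenylacetic acid | OC(=O)Cc1ccc(O)cc1O | starting material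
6 | 6-hydroxybenzofuran-2(3H)-one | O=C1Cc2ccc(O)cc2O1 | intermediate
7 | 6-(methoxymethoxy)benzofuran-2(3H)-one (not isolated) | COCOc1ccc2CC(=O)Oc2c1 | intermediate
8 | methyl 2-[2-hydroxy-4-(methoxymethoxy)phenyl]acetate | COC(=O)Cc1ccc(OCOC)cc1O | intermediate
9 | methyl 2-{4-(methoxymethoxy)-2-[2-(pivaloyloxy)-4-(triisopropylsilyloxy)benzyloxy]phenyl}acetate | COC(=O)Cc1ccc(OCOC)cc1OCc1ccc(O[Si](C(C)C)(C(C)C)C(C)C)cc1OC(=O)C(C)(C)C | intermediate
10 | methyl 2-diazo-2-{4-(methoxymethoxy)-2-[2-(pivaloyloxy)-4-(triisopropylsilyloxy)benzyloxy]phenyl}acetate | COC(=O)C(=[N+]=[N-])c1ccc(OCOC)cc1OCc1ccc(O[Si](C(C)C)(C(C)C)C(C)C)cc1OC(=O)C(C)(C)C | intermediate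
11 | methyl (2R,3S)-6-(methoxymethoxy)-2-[2-(pivaloyloxy)-4-(triisopropylsilyloxy)phenyl]-2,3-dihydrobenzofuran-3-carboxylate | COC(=O)[C@@H]1[C@H](c2ccc(O[Si](C(C)C)(C(C)C)C(C)C)cc2OC(=O)C(C)(C)C)Oc2cc(OCOC)ccc21 | intermediate
12 | 2-[(2R,3R)-3-(hydroxymethyl)-6-(methoxymethoxy)-2,3-dihydrobenzofuran-2-yl]-5-(triisopropylsilyloxy)phenol | OC[C@@H]1[C@H](c2ccc(O[Si](C(C)C)(C(C)C)C(C)C)cc2O)Oc2cc(OCOC)ccc21 | intermediate
13 | (6aR,11aR)-9-(methoxymethoxy)-3-(triisopropylsilyloxy)-6a,11a-dihydro-6H-benzofuro[3,2-c]chromene | C1[C@@H]2[C@H](c3ccc(O[Si](C(C)C)(C(C)C)C(C)C)cc3O1)Oc1cc(OCOC)ccc12 | intermediate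
14 | 5-(methoxymethoxy)-2-[(3R)-7-(triisopropylsilyloxy)-3,4-dihydro-2H-chromen-3-yl]phenol | COCOc1ccc([C@@H]2COc3cc(O[Si](C(C)C)(C(C)C)C(C)C)ccc3C2)c(O)c1 | intermediate
15 | 2-methylbut-3-en-2-ol | CC(C)(O)C=C | starting material
16 | lithium 2-methylbut-3-en-2-olate (not isolated) | [Li+].[O-]C(C)(C)C=C | intermediate
17 | isobutyl 2-methylbut-3-en-2-yl carbonate | CC(C)COC(=O)OC(C)(C)C=C | intermediate
18 | triisopropyl({(3R)-3-[4-(methoxymethoxy)-2-(2-methylbut-3-en-2-yloxy)phenyl]-3,4-dihydro-2H-chromen-7-yl}oxy)silane | COCOc1ccc([C@@H]2COc3cc(O[Si](C(C)C)(C(C)C)C(C)C)ccc3C2)c(OC(C)(C)C=C)c1 | intermediate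
19 | 5-(methoxymethoxy)-6-(3-methylbut-2-en-1-yl)-2-[(3R)-7-(triisopropylsilyloxy)-3,4-dihydro-2H-chromen-3-yl]cyclohexa-2,4-dien-1-one, both C6 epimers (not isolated) | COCOC1=CC=C([C@@H]2COc3cc(O[Si](C(C)C)(C(C)C)C(C)C)ccc3C2)C(=O)C1CC=C(C)C | intermediate
20 | 3-(methoxymethoxy)-2-(3-methylbut-2-en-1-yl)-6-[(3R)-7-(triisopropylsilyloxy)-3,4-dihydro-2H-chromen-3-yl]phenol | COCOc1ccc([C@@H]2COc3cc(O[Si](C(C)C)(C(C)C)C(C)C)ccc3C2)c(O)c1CC=C(C)C | intermediate
21 | 2-(3-methylbut-2-en-1-yl)-4-[(3R)-7-(triisopropylsilyloxy)-3,4-dihydro-2H-chromen-3-yl]benzene-1,3-diol | Oc1ccc([C@@H]2COc3cc(O[Si](C(C)C)(C(C)C)C(C)C)ccc3C2)c(O)c1CC=C(C)C | intermediate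
22 | 3-methylbut-2-enal (prenal) | CC(C)=CC=O | starting material
23 | 3-hydroxy-6-(3-methylbut-2-en-1-ylidene)-2-(3-methylbut-2-en-1-yl)-4-[(3R)-7-(triisopropylsilyloxy)-3,4-dihydro-2H-chromen-3-yl]cyclohexa-2,4-dien-1-one (ortho-quinone methide, not isolated) | O=C1C(CC=C(C)C)=C(O)C([C@@H]2COc3cc(O[Si](C(C)C)(C(C)C)C(C)C)ccc3C2)=CC1=CC=C(C)C | intermediate
24 | 2,2-dimethyl-8-(3-methylbut-2-en-1-yl)-6-[(3R)-7-(triisopropylsilyloxy)-3,4-dihydro-2H-chromen-3-yl]-2H-chromen-7-ol | CC(C)=CCc1c(O)c([C@@H]2COc3cc(O[Si](C(C)C)(C(C)C)C(C)C)ccc3C2)cc2c1OC(C)(C)C=C2 | intermediate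
25 | (3R)-3-[7-hydroxy-2,2-dimethyl-8-(3-methylbut-2-en-1-yl)-2H-chromen-6-yl]-3,4-dihydro-2H-chromen-7-ol | CC(C)=CCc1c(O)c([C@@H]2COc3cc(O)ccc3C2)cc2c1OC(C)(C)C=C2 | target

Total step count: 17.
Longest linear sequence: 14 steps (steps 1–3, 6–11 and 13–17, from 1).

Steps most likely to fail

1. Step 8. What may go wrong: the carbenoid may be diverted before it reaches the C4–H bond (attack of O2' to give an oxonium ylide that rearranges, addition to ring A, dimerisation). The ortho-pivaloyloxy group may also lower the facial and cis selectivity, so that C3 is not set cleanly. The fallback makes C3–C4 and the C3 stereocentre by auxiliary-controlled enolate alkylation (Evans alkylation) and sets out from 8 and 4. O-Benzylation of 8 (BnBr, K2CO3, acetone) gives methyl 2-[2-(benzyloxy)-4-(methoxymethoxy)phenyl]acetate F1. Saponification (LiOH, THF–H2O) gives 2-[2-(benzyloxy)-4-(methoxymethoxy)phenyl]acetic acid F2. PivCl and Et3N convert it into 2-[2-(benzyloxy)-4-(methoxymethoxy)phenyl]acetic pivalic anhydride F3, not isolated, which acylates lithiated (4R)-4-benzyl-1,3-oxazolidin-2-one to give (4R)-4-benzyl-3-{2-[2-(benzyloxy)-4-(methoxymethoxy)phenyl]acetyl}-1,3-oxazolidin-2-one F4. Alcohol 4 is converted by the Appel reaction (CBr4, PPh3, CH2Cl2, 0 °C) into 2-(bromomethyl)-5-(triisopropylsilyloxy)phenyl pivalate F5, used at once. The sodium enolate of F4 (NaN(SiMe3)2, THF, −78 °C) should be alkylated by F5 on the face remote from the benzyl group of the auxiliary. This gives 2-{(2R)-2-[2-(benzyloxy)-4-(methoxymethoxy)phenyl]-3-[(4R)-4-benzyl-2-oxo-1,3-oxazolidin-3-yl]-3-oxopropyl}-5-(triisopropylsilyloxy)phenyl pivalate F6, with the R configuration at the future C3. LiAlH4 (THF, −20 to 0 °C) removes auxiliary and pivalate to give (2R)-2-[2-(benzyloxy)-4-(methoxymethoxy)phenyl]-3-[2-hydroxy-4-(triisopropylsilyloxy)phenyl]propan-1-ol F7. Mitsunobu closure of ring C (PPh3, DIAD, THF) gives ({(3R)-3-[2-(benzyloxy)-4-(methoxymethoxy)phenyl]-3,4-dihydro-2H-chromen-7-yl}oxy)triisopropylsilane F8. Hydrogenolysis of the benzyl ether (H2, Pd/C, EtOAc) comes back to the route at 14.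

2. Step 13. What may go wrong: attack of the phenoxide at the unsubstituted allyl terminus, or equilibration of the tertiary ether to the linear prenyl ether, and slow reaction of the hindered phenol. The fallback sets out from 14. Copper-catalysed propargylation with 3-chloro-3-methylbut-1-yne (CuCl2·2H2O cat., DBU, MeCN, 0 °C) can place only the tertiary carbon on oxygen. It gives triisopropyl({(3R)-3-[4-(methoxymethoxy)-2-(2-methylbut-3-yn-2-yloxy)phenyl]-3,4-dihydro-2H-chromen-7-yl}oxy)silane F9. Partial hydrogenation over Pd/CaCO3 poisoned with Pb(OAc)2, with quinoline (Lindlar reduction), comes back to the route at 18.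

3. Step 16. What may go wrong: sluggish condensation at the hindered C5' with self-condensation of the enal, or loss of the silyl group under hot amine acetate, after which ring A would begin to compete. The fallback sets out from 21. Copper-catalysed O-propargylation with 3-chloro-3-methylbut-1-yne (CuCl2·2H2O cat., DBU, MeCN, 0 °C) should take the less hindered O4', since O2' is flanked on both sides. It gives 3-(2-methylbut-3-yn-2-yloxy)-2-(3-methylbut-2-en-1-yl)-6-[(3R)-7-(triisopropylsilyloxy)-3,4-dihydro-2H-chromen-3-yl]phenol F10. Heating (PhNEt2, 150 °C) triggers the propargyl Claisen shift to C5', the only free ortho position. This gives 3-hydroxy-2-(3-methylbut-2-en-1-yl)-6-(3-methylbuta-1,2-dien-1-yl)-4-[(3R)-7-(triisopropylsilyloxy)-3,4-dihydro-2H-chromen-3-yl]cyclohexa-2,4-dien-1-one F11, not isolated. A 1,5-hydrogen shift converts it into the ortho-quinone methide 23, and electrocyclisation comes back to the route at 24.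

Further compounds
F1 | step 8 | methyl 2-[2-(benzyloxy)-4-(methoxymethoxy)phenyl]acetate | COC(=O)Cc1ccc(OCOC)cc1OCc1ccccc1
F2 | step 8 | 2-[2-(benzyloxy)-4-(methoxymethoxy)phenyl]acetic acid | OC(=O)Cc1ccc(OCOC)cc1OCc1ccccc1
F3 | step 8 | 2-[2-(benzyloxy)-4-(methoxymethoxy)phenyl]acetic pivalic anhydride | CC(C)(C)C(=O)OC(=O)Cc1ccc(OCOC)cc1OCc1ccccc1
F4 | step 8 | (4R)-4-benzyl-3-{2-[2-(benzyloxy)-4-(methoxymethoxy)phenyl]acetyl}-1,3-oxazolidin-2-one | COCOc1ccc(CC(=O)N2[C@H](Cc3ccccc3)COC2=O)c(OCc2ccccc2)c1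
F5 | step 8 | 2-(bromomethyl)-5-(triisopropylsilyloxy)phenyl pivalate | BrCc1ccc(O[Si](C(C)C)(C(C)C)C(C)C)cc1OC(=O)C(C)(C)C
F6 | step 8 | 2-{(2R)-2-[2-(benzyloxy)-4-(methoxymethoxy)phenyl]-3-[(4R)-4-benzyl-2-oxo-1,3-oxazolidin-3-yl]-3-oxopropyl}-5-(triisopropylsilyloxy)phenyl pivalate | COCOc1ccc([C@@H](Cc2ccc(O[Si](C(C)C)(C(C)C)C(C)C)cc2OC(=O)C(C)(C)C)C(=O)N2[C@H](Cc3ccccc3)COC2=O)c(OCc2ccccc2)c1
F7 | step 8 | (2R)-2-[2-(benzyloxy)-4-(methoxymethoxy)phenyl]-3-[2-hydroxy-4-(triisopropylsilyloxy)phenyl]propan-1-ol | COCOc1ccc([C@@H](Cc2ccc(O[Si](C(C)C)(C(C)C)C(C)C)cc2O)CO)c(OCc2ccccc2)c1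
F8 | step 8 | ({(3R)-3-[2-(benzyloxy)-4-(methoxymethoxy)phenyl]-3,4-dihydro-2H-chromen-7-yl}oxy)triisopropylsilane | COCOc1ccc([C@@H]2COc3cc(O[Si](C(C)C)(C(C)C)C(C)C)ccc3C2)c(OCc2ccccc2)c1
F9 | step 13 | triisopropyl({(3R)-3-[4-(methoxymethoxy)-2-(2-methylbut-3-yn-2-yloxy)phenyl]-3,4-dihydro-2H-chromen-7-yl}oxy)silane | COCOc1ccc([C@@H]2COc3cc(O[Si](C(C)C)(C(C)C)C(C)C)ccc3C2)c(OC(C)(C)C#C)c1
F10 | step 16 | 3-(2-methylbut-3-yn-2-yloxy)-2-(3-methylbut-2-en-1-yl)-6-[(3R)-7-(triisopropylsilyloxy)-3,4-dihydro-2H-chromen-3-yl]phenol | C#CC(C)(C)Oc1ccc([C@@H]2COc3cc(O[Si](C(C)C)(C(C)C)C(C)C)ccc3C2)c(O)c1CC=C(C)C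
F11 | step 16 | 3-hydroxy-2-(3-methylbut-2-en-1-yl)-6-(3-methylbuta-1,2-dien-1-yl)-4-[(3R)-7-(triisopropylsilyloxy)-3,4-dihydro-2H-chromen-3-yl]cyclohexa-2,4-dien-1-one | O=C1C(CC=C(C)C)=C(O)C([C@@H]2COc3cc(O[Si](C(C)C)(C(C)C)C(C)C)ccc3C2)=CC1C=C=C(C)C
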